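**Retrosynthetic overview**

- The route rests on one feature: ring A (C4a, C5, C6, C7, C8, C8a) is a fully substituted phloroglucinol whose C4a–C8a edge is the enone C5=C6 bond of a 2-aryl-2,3-dihydropyran-4-one (ring C: O1, C2, C3, C4, C4a, C8a). Ring A can therefore be grown onto a preformed, enantioenriched ring C.
- Last disconnection: the three ring B acetates. Key disconnection: C4a–C5 and C8–C8a, giving a 2-prenyl-4-lavandulyl 1-methoxy-1,3-bis(silyloxy)diene and an (S)-5-sulfinyl dihydropyranone.
- The diene comes from (S)-limonene (ring cleavage, Wittig, methoxycarbonylation, prenylation, double silylation); the limonene stereocentre becomes the lavandulyl centre.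
- The pyranone comes from 2,4,6-triacetoxybenzaldehyde and Danishefsky's diene by asymmetric hetero-Diels–Alder reaction (sets C2), then C5 sulfenylation and S-oxidation.
- Ring order: ring B is bought, ring C is made in step 8, ring A in step 11.

Key step: step 11

Assumption: the (S,S) antipode of the (salen)CrBF4 catalyst is taken to direct the diene to the Si face of aldehyde 11 (giving 2S); if the sense with this 2,6-disubstituted aldehyde proves opposite, the (R,R) complex is used and nothing else changes.

**Step 1**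
Reactants: 1 (S)-limonene
Product: 3 (3S)-6-oxo-3-(prop-1-en-2-yl)heptanal, via secondary ozonide 2 (not isolated)
Conditions: O3 (1.0 equiv, Sudan Red 7B end-point), CH2Cl2, −78 °C; PPh3, −78 → 23 °C
Reagents that add atoms: ozone, [O-][O+]=O
Why: Chemoselective ozonolysis, because the trisubstituted ring alkene is more electron-rich than the 1,1-disubstituted isopropenyl alkene and should consume the single equivalent of ozone first, leaving the stereocentre untouched.

**Step 2**
Reactants: 3 (3S)-6-oxo-3-(prop-1-en-2-yl)heptanal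
Product: 4 (5S)-8-methyl-5-(prop-1-en-2-yl)non-7-en-2-one
Conditions: i-PrPPh3I, n-BuLi, THF, 0 °C; then 3, −78 → 0 °C
Reagents that add atoms: isopropyltriphenylphosphonium iodide, CC(C)[P+](c1ccccc1)(c1ccccc1)c1ccccc1.[I-]
Why: Wittig olefination, in which the hindered non-stabilised ylide should add to the aldehyde far faster than to the methyl ketone at low temperature.

**Step 3**
Reactants: 4 (5S)-8-methyl-5-(prop-1-en-2-yl)non-7-en-2-one
Product: 5 methyl (6S)-9-methyl-3-oxo-6-(prop-1-en-2-yl)dec-8-enoate
Conditions: NaH, (MeO)2CO, THF, reflux (slow addition of 4); then AcOH, H2O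
Reagents that add atoms: dimethyl carbonate, COC(=O)OC
Why: Crossed Claisen condensation (methoxycarbonylation) at the less hindered methyl terminus, driven by formation of the β-keto ester enolate; the stereocentre is remote from the carbonyl and cannot enolise.

**Step 4**
Reactants: 5 methyl (6S)-9-methyl-3-oxo-6-(prop-1-en-2-yl)dec-8-enoate; 6 prenyl bromide (1-bromo-3-methylbut-2-ene)
Product: 7 methyl (6S)-9-methyl-2-(3-methylbut-2-en-1-yl)-3-oxo-6-(prop-1-en-2-yl)dec-8-enoate (both C2 epimers)
Conditions: NaH (1.0 equiv), THF, 0 °C; then 6 (0.95 equiv), 0 → 23 °C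
Reagents that add atoms: none
Why: C-alkylation of the β-keto ester enolate with an allylic bromide, kept to mono-alkylation by the slight deficit of bromide; the new C2 centre is irrelevant because it becomes sp2.

**Step 5**
Reactants: 7 methyl (6S)-9-methyl-2-(3-methylbut-2-en-1-yl)-3-oxo-6-(prop-1-en-2-yl)dec-8-enoate
Product: 8 methyl (6S)-9-methyl-2-(3-methylbut-2-en-1-yl)-6-(prop-1-en-2-yl)-3-(trimethylsilyloxy)deca-2,8-dienoate (C2=C3 geometry not defined)
Conditions: TMSCl, Et3N, toluene, 23 °C, 72 h; filtration under argon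
Reagents that add atoms: chlorotrimethylsilane, C[Si](C)(C)Cl
Why: O-silylation of the β-keto ester enol under amine base, the standard first stage in making 1,3-bis(silyloxy)dienes.

**Step 6**
Reactants: 8 methyl (6S)-9-methyl-2-(3-methylbut-2-en-1-yl)-6-(prop-1-en-2-yl)-3-(trimethylsilyloxy)deca-2,8-dienoate
Product: 9 (6R)-1-methoxy-9-methyl-2-(3-methylbut-2-en-1-yl)-6-(prop-1-en-2-yl)-1,3-bis(trimethylsilyloxy)deca-1,3,8-triene (same spatial arrangement as 8, the descriptor changes only by priority; used crude)
Conditions: LDA (commercial solution), THF, −78 °C; TMSCl, −78 → 0 °C; pentane, filtration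
Reagents that add atoms: chlorotrimethylsilane, C[Si](C)(C)Cl
Why: γ-Deprotonation of the silyloxy enoate gives the ester dienolate (the only site whose anion is stabilised by the ester), and O-silylation of this dienolate should give the diene.

**Step 7**
Reactants: 10 2,4,6-trihydroxybenzaldehyde
Product: 11 2,4,6-triacetoxybenzaldehyde
Conditions: Ac2O, pyridine, DMAP (cat.), CH2Cl2, 0 → 23 °C
Reagents that add atoms: acetic anhydride, CC(=O)OC(C)=O
Why: Exhaustive O-acetylation; the acetates make the aldehyde more electrophilic for step 8 and make the later benzylic C2–O1 bond less prone to ionise.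

**Step 8**
Reactants: 11 2,4,6-triacetoxybenzaldehyde; 12 Danishefsky's diene ((E)-1-methoxy-3-(trimethylsilyloxy)buta-1,3-diene)
Product: 14 (2S)-2-(2,4,6-triacetoxyphenyl)-2,3-dihydro-4H-pyran-4-one, via methoxy silyloxy dihydropyran 13 (not isolated)
Conditions: (S,S)-(salen)CrBF4 [N,N'-bis(3,5-di-tert-butylsalicylidene)-1,2-cyclohexanediamine complex of trivalent chromium, tetrafluoroborate] (5 mol %), 4 Å MS, t-BuOMe, −30 °C; then TFA, CH2Cl2, 0 °C
Reagents that add atoms: none
Why: Catalytic asymmetric hetero-Diels–Alder reaction in which the chiral Lewis acid should expose the Si face of the aldehyde and so set C2 as S; TFA then expels methanol and the silyl group from 13 to give the enone without touching the aryl acetates.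

**Step 9**
Reactants: 14 (2S)-2-(2,4,6-triacetoxyphenyl)-2,3-dihydro-4H-pyran-4-one
Product: 16 (2S)-5-(phenylsulfanyl)-2-(2,4,6-triacetoxyphenyl)-2,3-dihydro-4H-pyran-4-one, via chloro sulfide adduct 15 (not isolated)
Conditions: PhSCl, CH2Cl2, −78 → 0 °C; then Et3N, 0 °C
Reagents that add atoms: benzenesulfenyl chloride, ClSc1ccccc1
Why: Electrophilic α-sulfenylation of a vinylogous ester: the sulfenyl chloride should attack the nucleophilic C5 (not C3), chloride is taken up at the oxocarbenium carbon C6, and Et3N removes HCl to restore the enone; C2 is not involved.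

**Step 10**
Reactants: 16 (2S)-5-(phenylsulfanyl)-2-(2,4,6-triacetoxyphenyl)-2,3-dihydro-4H-pyran-4-one
Product: 17 (2S)-5-(phenylsulfinyl)-2-(2,4,6-triacetoxyphenyl)-2,3-dihydro-4H-pyran-4-one (both sulfur epimers, used as the mixture)
Conditions: mCPBA (1.0 equiv), CH2Cl2, −78 °C
Reagents that add atoms: 3-chloroperbenzoic acid, O=C(OO)c1cccc(Cl)c1
Why: Sulfide to sulfoxide oxidation with one equivalent of peracid at low temperature should outpace any attack on the electron-poor enone; the vinyl sulfoxide has no β-hydrogen and so should be stable, and the sulfur configuration is irrelevant because sulfur is lost in step 11.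

**Step 11**
Reactants: 9 the bis(silyloxy)diene (2 equiv); 17 (2S)-5-(phenylsulfinyl)-2-(2,4,6-triacetoxyphenyl)-2,3-dihydro-4H-pyran-4-one
Product: 20 (2S)-5,7-dihydroxy-6-(3-methylbut-2-en-1-yl)-8-[(2R)-5-methyl-2-(prop-1-en-2-yl)hex-4-en-1-yl]-2-(2,4,6-triacetoxyphenyl)-2,3-dihydro-4H-chromen-4-one, via sulfinyl cycloadduct 18 (not isolated), via dihydroarene ketal 19 (not isolated)
Conditions: toluene, 23 → 80 °C; then 0.5 M HCl, THF, 0 °C
Reagents that add atoms: none
Why: Proposed new method: diene 9 should add across C5=C6 of 17 in a polarity-matched, normal-demand [4+2] cycloaddition in which its terminal carbon (largest HOMO coefficient, future C8) bonds to the oxygen-bearing β-carbon C6 (future C8a, activated by both C=O and S=O) and its ketene acetal carbon (future C5) bonds to the sulfinyl-bearing α-carbon (future C4a), giving 18; the closest known reactions are Diels–Alder/aromatisation sequences of 1-methoxy-1,3-bis(silyloxy)butadienes with haloquinones and of oxygenated dienes with 2-sulfinyl enones and sulfinylquinones, which shed the sulfoxide spontaneously. Ring A is closed as a six-membered carbocycle by the cycloaddition itself or, if the process is stepwise, by Mukaiyama–Michael addition followed by 6-endo-trig attack of the α-sulfinyl enol silane on the β,β-dioxygenated enone left from the diene. In 18 the sulfinyl group at C4a and the hydrogen at C8a are cis (as they were on the dienophile), so thermal syn-elimination of benzenesulfenic acid restores C4a=C8a (19); acid then removes both silyl groups, collapses the C5 hemiketal with loss of methanol and lets the C8 hydrogen tautomerise to give the phloroglucinol. No lasting stereocentre is created: the transient sp3 centres C4a, C8 and C8a are erased on aromatisation, while C2 and the lavandulyl centre are carried through unchanged because the C2–O1 bond is never broken under these neutral to weakly acidic conditions. The selectivity needed is regiochemical (lavandulyl next to O1, 5-OH next to C4) and is secured by the matched polarisation of the two partners, with the prenyl group on the central diene carbon also blocking the competing [3+3] aldol mode, whose adduct could not aromatise.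

**Step 12**
Reactants: 20 the ring B triacetate
Product: 21 (2S)-5,7-dihydroxy-6-(3-methylbut-2-en-1-yl)-8-[(2R)-5-methyl-2-(prop-1-en-2-yl)hex-4-en-1-yl]-2-(2,4,6-trihydroxyphenyl)-2,3-dihydro-4H-chromen-4-one (CNP0163831.1)
Conditions: NH4OAc (10 equiv), MeOH/H2O (4:1), 23 °C
Reagents that add atoms: none
Why: Neutral ammonium acetate-mediated methanolysis of aryl acetates should free the three ring B phenols without the strong base that would open the flavanone (retro-oxa-Michael) or ionise the C2–O1 bond, and without the acid that would cyclise the prenyl groups onto the phenols.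

**Compound list**

1 | (S)-limonene, (4S)-1-methyl-4-(prop-1-en-2-yl)cyclohex-1-ene | CC1=CC[C@H](CC1)C(C)=C | starting material
2 | secondary ozonide of the ring alkene of 1 (new ring carbons unassigned) | CC12CC[C@H](C(C)=C)CC(O1)OO2 | intermediate
3 | (3S)-6-oxo-3-(prop-1-en-2-yl)heptanal | CC(=O)CC[C@H](C(C)=C)CC=O | intermediate
4 | (5S)-8-methyl-5-(prop-1-en-2-yl)non-7-en-2-one | CC(=O)CC[C@H](C(C)=C)CC=C(C)C | intermediate
5 | methyl (6S)-9-methyl-3-oxo-6-(prop-1-en-2-yl)dec-8-enoate | COC(=O)CC(=O)CC[C@H](C(C)=C)CC=C(C)C | intermediate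
6 | prenyl bromide, 1-bromo-3-methylbut-2-ene | CC(C)=CCBr | starting material
7 | methyl (6S)-9-methyl-2-(3-methylbut-2-en-1-yl)-3-oxo-6-(prop-1-en-2-yl)dec-8-enoate, both C2 epimers | COC(=O)C(CC=C(C)C)C(=O)CC[C@H](C(C)=C)CC=C(C)C | intermediate
8 | methyl (6S)-9-methyl-2-(3-methylbut-2-en-1-yl)-6-(prop-1-en-2-yl)-3-(trimethylsilyloxy)deca-2,8-dienoate | COC(=O)C(CC=C(C)C)=C(O[Si](C)(C)C)CC[C@H](C(C)=C)CC=C(C)C | intermediate
9 | (6R)-1-methoxy-9-methyl-2-(3-methylbut-2-en-1-yl)-6-(prop-1-en-2-yl)-1,3-bis(trimethylsilyloxy)deca-1,3,8-triene | COC(O[Si](C)(C)C)=C(CC=C(C)C)C(O[Si](C)(C)C)=CC[C@H](C(C)=C)CC=C(C)C | intermediate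
10 | 2,4,6-trihydroxybenzaldehyde | O=Cc1c(O)cc(O)cc1O | starting material
11 | 2,4,6-triacetoxybenzaldehyde | O=Cc1c(OC(C)=O)cc(OC(C)=O)cc1OC(C)=O | intermediate
12 | Danishefsky's diene, (E)-1-methoxy-3-(trimethylsilyloxy)buta-1,3-diene | CO/C=C/C(=C)O[Si](C)(C)C | starting material
13 | (6S)-2-methoxy-6-(2,4,6-triacetoxyphenyl)-4-(trimethylsilyloxy)-5,6-dihydro-2H-pyran (acetal carbon unassigned) | COC1C=C(O[Si](C)(C)C)C[C@@H](c2c(OC(C)=O)cc(OC(C)=O)cc2OC(C)=O)O1 | intermediate
14 | (2S)-2-(2,4,6-triacetoxyphenyl)-2,3-dihydro-4H-pyran-4-one | O=C1C=CO[C@H](c2c(OC(C)=O)cc(OC(C)=O)cc2OC(C)=O)C1 | intermediate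
15 | (6S)-2-chloro-3-(phenylsulfanyl)-6-(2,4,6-triacetoxyphenyl)tetrahydropyran-4-one (C2 and C3 unassigned) | O=C1C[C@@H](c2c(OC(C)=O)cc(OC(C)=O)cc2OC(C)=O)OC(Cl)C1Sc1ccccc1 | intermediate
16 | (2S)-5-(phenylsulfanyl)-2-(2,4,6-triacetoxyphenyl)-2,3-dihydro-4H-pyran-4-one | O=C1C[C@@H](c2c(OC(C)=O)cc(OC(C)=O)cc2OC(C)=O)OC=C1Sc1ccccc1 | intermediate
17 | (2S)-5-(phenylsulfinyl)-2-(2,4,6-triacetoxyphenyl)-2,3-dihydro-4H-pyran-4-one, both sulfur epimers | O=S(c1ccccc1)C1=CO[C@H](c2c(OC(C)=O)cc(OC(C)=O)cc2OC(C)=O)CC1=O | intermediate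
18 | cycloadduct: (2S)-5-methoxy-4a-(phenylsulfinyl)-6-prenyl-8-lavandulyl-5,7-bis(trimethylsilyloxy)-2-(2,4,6-triacetoxyphenyl)-2,3,4a,5,8,8a-hexahydro-4H-chromen-4-one (C4a, C5, C8, C8a unassigned) | COC1(O[Si](C)(C)C)C(CC=C(C)C)=C(O[Si](C)(C)C)C(C[C@H](C(C)=C)CC=C(C)C)C2O[C@H](c3c(OC(C)=O)cc(OC(C)=O)cc3OC(C)=O)CC(=O)C12S(=O)c1ccccc1 | intermediate
19 | (2S)-5-methoxy-6-prenyl-8-lavandulyl-5,7-bis(trimethylsilyloxy)-2-(2,4,6-triacetoxyphenyl)-2,3,5,8-tetrahydro-4H-chromen-4-one (C5, C8 unassigned) | COC1(O[Si](C)(C)C)C(CC=C(C)C)=C(O[Si](C)(C)C)C(C[C@H](C(C)=C)CC=C(C)C)C2=C1C(=O)C[C@@H](c1c(OC(C)=O)cc(OC(C)=O)cc1OC(C)=O)O2 | intermediate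
20 | (2S)-5,7-dihydroxy-6-(3-methylbut-2-en-1-yl)-8-[(2R)-5-methyl-2-(prop-1-en-2-yl)hex-4-en-1-yl]-2-(2,4,6-triacetoxyphenyl)-2,3-dihydro-4H-chromen-4-one | C=C(C)[C@H](CC=C(C)C)Cc1c(O)c(CC=C(C)C)c(O)c2c1O[C@H](c1c(OC(C)=O)cc(OC(C)=O)cc1OC(C)=O)CC2=O | intermediate
21 | (2S)-5,7-dihydroxy-6-(3-methylbut-2-en-1-yl)-8-[(2R)-5-methyl-2-(prop-1-en-2-yl)hex-4-en-1-yl]-2-(2,4,6-trihydroxyphenyl)-2,3-dihydro-4H-chromen-4-one | C=C(C)[C@H](CC=C(C)C)Cc1c(O)c(CC=C(C)C)c(O)c2c1O[C@H](c1c(O)cc(O)cc1O)CC2=O | target

**Step count**

Total steps: 12. Longest linear sequence: 8 steps (steps 1–6, 11, 12); the pyranone branch is steps 7–10.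

**Steps most likely to fail**

1. Step 11 (proposed new method). The second bond, C4a–C5, joins two fully substituted carbons and may not form, so the sequence could stop after the first C–C bond or the diene could be protodesilylated by the benzenesulfenic acid released. The fallback makes the two bonds in separate, individually known operations, setting out from 9 and 17. TiCl4-mediated Mukaiyama–Michael addition (CH2Cl2, −78 °C) of the diene terminus to C6 of 17, with aqueous work-up, should give the β-keto sulfoxide Michael adduct F1. Warming in toluene (70 °C, CaCO3) should expel benzenesulfenic acid towards the only β-hydrogen, on the oxygen-bearing carbon, and give the 6-substituted dihydropyranone F2, a masked 3,5,7-triketo ester. Mg(OMe)2 in MeOH should then bring about the biomimetic Claisen cyclisation (the pyranone α-carbon onto the ester, then tautomerisation to the phloroglucinol) with methanolysis of the three acetates in the same pot, so the route is rejoined at target 21. The basic last operation puts C2 at more risk than the main route does.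

2. Step 8. Facial selectivity and turnover may be poor because the aldehyde is 2,6-disubstituted and its acetate carbonyls can bind the Lewis acid. The fallback replaces the catalytic cycloaddition by a reagent-controlled aldol and ring closure, setting out from 11. The diisopinocampheylboron enolate of (E)-4-chlorobut-3-en-2-one ((+)-Ipc2BCl, i-Pr2NEt, Et2O, −78 °C; the antipode if the facial sense proves opposite) should add to 11 to give the β-hydroxy β'-chlorovinyl ketone F3. TMSOTf and i-Pr2NEt (CH2Cl2, −78 → 0 °C) should then close the ring by oxa-Michael addition and loss of chloride, returning to the route at 14.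

3. Step 9. The sulfenyl chloride adduct may fail to eliminate cleanly, or the labile 6-chloro ether 15 may hydrolyse and open the ring before the enone is restored. The fallback separates halogenation from C–S bond formation, setting out from 14. Iodination at C5 (I2, pyridine, CH2Cl2, 0 → 23 °C) should give the 5-iodo dihydropyranone F4. Migita-type coupling with PhSSnBu3 (Pd(PPh3)4, a zerovalent palladium catalyst, toluene, 100 °C) should install the phenylsulfanyl group under neutral conditions that spare the acetates, returning to the route at 16.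

**Further compounds**

F1 | step 11 | Michael adduct: methyl 9-methyl-2-(3-methylbut-2-en-1-yl)-3-oxo-4-[(6S)-4-oxo-3-(phenylsulfinyl)-6-(2,4,6-triacetoxyphenyl)tetrahydropyran-2-yl]-6-(prop-1-en-2-yl)dec-8-enoate (lavandulyl centre as in 9, other centres unassigned) | COC(=O)C(CC=C(C)C)C(=O)C(C[C@H](C(C)=C)CC=C(C)C)C1O[C@H](c2c(OC(C)=O)cc(OC(C)=O)cc2OC(C)=O)CC(=O)C1S(=O)c1ccccc1
F2 | step 11 | 6-substituted dihydropyranone: methyl 9-methyl-2-(3-methylbut-2-en-1-yl)-3-oxo-4-[(2S)-4-oxo-2-(2,4,6-triacetoxyphenyl)-2,3-dihydro-4H-pyran-6-yl]-6-(prop-1-en-2-yl)dec-8-enoate (lavandulyl centre as in 9) | COC(=O)C(CC=C(C)C)C(=O)C(C[C@H](C(C)=C)CC=C(C)C)C1=CC(=O)C[C@@H](c2c(OC(C)=O)cc(OC(C)=O)cc2OC(C)=O)O1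
F3 | step 8 | (S,E)-1-chloro-5-hydroxy-5-(2,4,6-triacetoxyphenyl)pent-1-en-3-one | Cl/C=C/C(=O)C[C@H](O)c1c(OC(C)=O)cc(OC(C)=O)cc1OC(C)=O
F4 | step 9 | (2S)-5-iodo-2-(2,4,6-triacetoxyphenyl)-2,3-dihydro-4H-pyran-4-one | O=C1C[C@@H](c2c(OC(C)=O)cc(OC(C)=O)cc2OC(C)=O)OC=C1I
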